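**Plan**

- Retrosynthesis: ring A (the 4-hydroxyphenyl ring; C1 bears the CH2CH2 bridge, C4 the OH) is taken back to a cyclohex-2-enone and cut at C1–C6 and C2–C3 into a 4-arylbutanal and methyl vinyl ketone. The butanal chain is then cut at the ring B aryl–CH2 bond, the ring C–ring D bridge at its CH2–CH2 bond, and the diaryl ether at the ring C C–O bond.
- Enabling feature: ring A carries only the bridge at C1 and a free hydroxyl at C4, which is the pattern of a 4-alkylcyclohex-2-enone one dehydrogenation below the phenol. The C4 oxygen therefore arrives as the ketone oxygen of methyl vinyl ketone and never needs protection.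
- Forward: rings B, C and D are bought as arenes and joined first (SNAr for B–O–C, lateral lithiation/alkylation for C–CH2CH2–D). A four-carbon aldehyde chain is attached to ring B by B-alkyl Suzuki coupling, and ring A, the only ring that is built, closes last by enamine Michael addition/aldol condensation.
- End game: aerobic dehydrogenation to the ring A phenol, saponification of the ring D ester, hydrogenolysis of the ring D benzyl ether.
- Stereochemistry: the target has no stereocentre. The one sp3 centre made in the annulation (C1 of ring A) is racemic and is erased on aromatisation.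

Key step: step 9

Assumption: compounds 1, 2, 6, 11 and 15 are taken as purchasable. Ring B is the central 1,3,5-trisubstituted ring, ring C the para-phenylene, ring D the salicylic acid ring.

**Route**

Step 1
Reactants: 1 3-bromo-5-methoxyphenol; 2 para-fluorobenzaldehyde (4-fluorobenzaldehyde)
Product: 3 4-(3-bromo-5-methoxyphenoxy)benzaldehyde
Conditions: K2CO3, DMF, 110 °C
Reagents that add atoms: none
Why: Nucleophilic aromatic substitution in which the phenoxide of 1 displaces fluoride para to the formyl group through a Meisenheimer adduct, the unactivated aryl bromide staying inert.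

Step 2
Reactants: 3 4-(3-bromo-5-methoxyphenoxy)benzaldehyde
Product: 4 [4-(3-bromo-5-methoxyphenoxy)phenyl]methanol
Conditions: NaBH4, MeOH/THF, 0 °C
Reagents that add atoms: none
Why: Borohydride reduction of an aryl aldehyde to the benzylic alcohol, which leaves the aryl bromide and the diaryl ether untouched.

Step 3
Reactants: 4 [4-(3-bromo-5-methoxyphenoxy)phenyl]methanol
Product: 5 1-bromo-3-[4-(bromomethyl)phenoxy]-5-methoxybenzene
Conditions: PBr3, CH2Cl2, 0 °C to rt
Reagents that add atoms: phosphorus tribromide, BrP(Br)Br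
Why: Bromination of a primary benzylic alcohol through its phosphite ester and SN2 displacement by bromide, helped by the para-aryloxy group.

Step 4
Reactants: 6 methyl 2,4-dihydroxy-6-methylbenzoate
Product: 7 methyl 2-hydroxy-4-methoxy-6-methylbenzoate
Conditions: MeI (1.1 equiv), K2CO3, acetone, 40 °C
Reagents that add atoms: iodomethane, CI
Why: Williamson etherification that should be selective for the 4-hydroxyl, because the 2-hydroxyl is held in a hydrogen bond to the ester carbonyl and is much less nucleophilic.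

Step 5
Reactants: 7 methyl 2-hydroxy-4-methoxy-6-methylbenzoate
Product: 8 methyl 2-(benzyloxy)-4-methoxy-6-methylbenzoate
Conditions: BnBr, K2CO3, DMF, 70 °C
Reagents that add atoms: benzyl bromide, BrCc1ccccc1
Why: Williamson benzylation of the chelated phenol under more forcing conditions, which removes the only acidic proton before the lateral lithiation.

Step 6
Reactants: 8 methyl 2-(benzyloxy)-4-methoxy-6-methylbenzoate; 5 1-bromo-3-[4-(bromomethyl)phenoxy]-5-methoxybenzene
Product: 10 methyl 2-(benzyloxy)-6-{2-[4-(3-bromo-5-methoxyphenoxy)phenyl]ethyl}-4-methoxybenzoate, via lithiated toluate 9 (not isolated)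
Conditions: LiN(iPr)2, THF, −78 °C; then 5, −78 to −30 °C
Reagents that add atoms: none
Why: Lateral lithiation of the ortho-toluate gives the ester-stabilised benzylic anion 9, which is alkylated by the benzylic bromide in an SN2 reaction, the aryl bromide not exchanging with this stabilised anion at low temperature.

Step 7
Reactants: 10 methyl 2-(benzyloxy)-6-{2-[4-(3-bromo-5-methoxyphenoxy)phenyl]ethyl}-4-methoxybenzoate; 11 4,4-diethoxybut-1-ene
Product: 13 methyl 2-(benzyloxy)-6-{2-[4-(3-(4,4-diethoxybutyl)-5-methoxyphenoxy)phenyl]ethyl}-4-methoxybenzoate, via alkylborane 12 (not isolated)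
Conditions: 11, 9-BBN, THF, 0 °C to rt; then 10, PdCl2(dppf) (5 mol%; dppf = 1,1'-bis(diphenylphosphino)ferrocene), K3PO4 (aq), DMF, 60 °C
Reagents that add atoms: none
Why: Anti-Markovnikov hydroboration of the terminal alkene followed by B-alkyl Suzuki–Miyaura coupling at the ring B bromide, conditions that the acetal, the benzyl ether and the hindered benzoate tolerate.

Step 8
Reactants: 13 methyl 2-(benzyloxy)-6-{2-[4-(3-(4,4-diethoxybutyl)-5-methoxyphenoxy)phenyl]ethyl}-4-methoxybenzoate
Product: 14 methyl 2-(benzyloxy)-4-methoxy-6-{2-[4-(3-methoxy-5-(4-oxobutyl)phenoxy)phenyl]ethyl}benzoate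
Conditions: 1 M HCl, THF, rt
Reagents that add atoms: water, O
Why: Acid-catalysed hydrolysis of the diethyl acetal through the oxocarbenium ion, to which the ethers and the hindered ester are stable at room temperature.

Step 9
Reactants: 14 methyl 2-(benzyloxy)-4-methoxy-6-{2-[4-(3-methoxy-5-(4-oxobutyl)phenoxy)phenyl]ethyl}benzoate; 15 but-3-en-2-one (methyl vinyl ketone)
Product: 19 methyl 2-(benzyloxy)-4-methoxy-6-{2-[4-(3-methoxy-5-[2-(4-oxocyclohex-2-en-1-yl)ethyl]phenoxy)phenyl]ethyl}benzoate (racemic), via pyrrolidine enamine 16 (not isolated), via keto aldehyde 17 (not isolated), via aldol 18 (not isolated)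
Conditions: pyrrolidine, 4 Å MS, PhMe, 0 °C to rt; then 15, 0 °C to rt; then AcOH/NaOAc/H2O, 70 °C
Reagents that add atoms: none
Why: Condensation of 14 with pyrrolidine gives the E-enamine 16, whose nucleophilic carbon (the aldehyde α-carbon, future C1 of ring A) adds to the terminal carbon of 15 (future C6), and buffered hydrolysis of the adduct releases keto aldehyde 17. The enol of the methyl ketone then attacks the aldehyde carbon, joining C3 to C2, and aldol 18 loses water by E1cB elimination to the conjugated enone 19. This is the enamine variant of the Robinson annulation (Stork enamine Michael addition followed by aldol condensation), the standard entry to 4-alkylcyclohex-2-enones from aldehydes. Ring A closes in a 6-(enolendo)-exo-trig aldol, both enol carbons lying inside the new ring and the aldehyde oxygen outside it. The lasting new stereocentre (C1 of ring A) and the transient carbinol centre of 18 are formed without any controlling element, and none is needed because dehydration and the later aromatisation remove both. The step needs a single conjugate addition and a single aldol regiochemistry: the first adduct is held as an aminal or a hindered trisubstituted enamine that adds a second molecule of 15 only slowly, only the methyl-to-aldehyde pairing in 17 gives a six-membered ring (the others would give cyclobutanes), and the ring D ester has no α-hydrogen and is too hindered to be attacked.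

Step 10
Reactants: 19 methyl 2-(benzyloxy)-4-methoxy-6-{2-[4-(3-methoxy-5-[2-(4-oxocyclohex-2-en-1-yl)ethyl]phenoxy)phenyl]ethyl}benzoate
Product: 21 methyl 2-(benzyloxy)-6-{2-[4-(3-[2-(4-hydroxyphenyl)ethyl]-5-methoxyphenoxy)phenyl]ethyl}-4-methoxybenzoate, via cyclohexadienone 20 (not isolated)
Conditions: Pd(OCOCF3)2 (5 mol%), 2-(dimethylamino)pyridine (10 mol%), TsOH (20 mol%), O2 (1 atm), DMSO, 80 °C
Reagents that add atoms: none
Why: Palladium-catalysed aerobic dehydrogenation of a cyclohexenone, in which the divalent palladium enolate undergoes β-hydride elimination to the cross-conjugated dienone 20 that tautomerises to the phenol, while O2 returns zerovalent palladium to the divalent state.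

Step 11
Reactants: 21 methyl 2-(benzyloxy)-6-{2-[4-(3-[2-(4-hydroxyphenyl)ethyl]-5-methoxyphenoxy)phenyl]ethyl}-4-methoxybenzoate
Product: 22 2-(benzyloxy)-6-{2-[4-(3-[2-(4-hydroxyphenyl)ethyl]-5-methoxyphenoxy)phenyl]ethyl}-4-methoxybenzoic acid
Conditions: KOH, DMSO/H2O, 90 °C (under N2); then 1 M HCl, 0 °C
Reagents that add atoms: potassium hydroxide, [K+].[OH-]
Why: Saponification of a di-ortho-substituted methyl benzoate, which needs hot hydroxide in a dipolar medium; the phenoxide, benzyl ether and aryl ethers are base-stable, and the 2-benzyloxy acid should not decarboxylate on cold acidification.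

Step 12
Reactants: 22 2-(benzyloxy)-6-{2-[4-(3-[2-(4-hydroxyphenyl)ethyl]-5-methoxyphenoxy)phenyl]ethyl}-4-methoxybenzoic acid
Product: 23 2-hydroxy-6-{2-[4-(3-[2-(4-hydroxyphenyl)ethyl]-5-methoxyphenoxy)phenyl]ethyl}-4-methoxybenzoic acid (CNP0188714.0)
Conditions: H2 (1 atm), 10% Pd/C, EtOAc/MeOH, rt
Reagents that add atoms: none
Why: Hydrogenolysis of the benzyl aryl ether over palladium on carbon under neutral conditions, which frees the ring D phenol without touching the diaryl ether, the methyl ethers or the acid.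

**Compound list**

1 | 3-bromo-5-methoxyphenol | COc1cc(O)cc(Br)c1 | starting material
2 | para-fluorobenzaldehyde (4-fluorobenzaldehyde) | O=Cc1ccc(F)cc1 | starting material
3 | 4-(3-bromo-5-methoxyphenoxy)benzaldehyde | COc1cc(Br)cc(Oc2ccc(C=O)cc2)c1 | intermediate
4 | [4-(3-bromo-5-methoxyphenoxy)phenyl]methanol | COc1cc(Br)cc(Oc2ccc(CO)cc2)c1 | intermediate
5 | 1-bromo-3-[4-(bromomethyl)phenoxy]-5-methoxybenzene | COc1cc(Br)cc(Oc2ccc(CBr)cc2)c1 | intermediate
6 | methyl 2,4-dihydroxy-6-methylbenzoate | COC(=O)c1c(C)cc(O)cc1O | starting material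
7 | methyl 2-hydroxy-4-methoxy-6-methylbenzoate | COC(=O)c1c(C)cc(OC)cc1O | intermediate
8 | methyl 2-(benzyloxy)-4-methoxy-6-methylbenzoate | COC(=O)c1c(C)cc(OC)cc1OCc1ccccc1 | intermediate
9 | methyl 2-(benzyloxy)-6-(lithiomethyl)-4-methoxybenzoate (lithiated toluate, not isolated) | COC(=O)c1c(C[Li])cc(OC)cc1OCc1ccccc1 | intermediate
10 | methyl 2-(benzyloxy)-6-{2-[4-(3-bromo-5-methoxyphenoxy)phenyl]ethyl}-4-methoxybenzoate | COC(=O)c1c(CCc2ccc(Oc3cc(Br)cc(OC)c3)cc2)cc(OC)cc1OCc1ccccc1 | intermediate
11 | 4,4-diethoxybut-1-ene | C=CCC(OCC)OCC | starting material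
12 | 9-(4,4-diethoxybutyl)-9-borabicyclo[3.3.1]nonane (not isolated) | CCOC(CCCB1C2CCCC1CCC2)OCC | intermediate
13 | methyl 2-(benzyloxy)-6-{2-[4-(3-(4,4-diethoxybutyl)-5-methoxyphenoxy)phenyl]ethyl}-4-methoxybenzoate | COC(=O)c1c(CCc2ccc(Oc3cc(CCCC(OCC)OCC)cc(OC)c3)cc2)cc(OC)cc1OCc1ccccc1 | intermediate
14 | methyl 2-(benzyloxy)-4-methoxy-6-{2-[4-(3-methoxy-5-(4-oxobutyl)phenoxy)phenyl]ethyl}benzoate | COC(=O)c1c(CCc2ccc(Oc3cc(CCCC=O)cc(OC)c3)cc2)cc(OC)cc1OCc1ccccc1 | intermediate
15 | but-3-en-2-one (methyl vinyl ketone) | C=CC(C)=O | starting material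
16 | methyl 2-(benzyloxy)-4-methoxy-6-{2-[4-(3-methoxy-5-[(E)-4-(pyrrolidin-1-yl)but-3-enyl]phenoxy)phenyl]ethyl}benzoate (enamine, not isolated) | COC(=O)c1c(CCc2ccc(Oc3cc(CC/C=C/N4CCCC4)cc(OC)c3)cc2)cc(OC)cc1OCc1ccccc1 | intermediate
17 | methyl 2-(benzyloxy)-6-{2-[4-(3-(3-formyl-6-oxoheptyl)-5-methoxyphenoxy)phenyl]ethyl}-4-methoxybenzoate (racemic, not isolated) | COC(=O)c1c(CCc2ccc(Oc3cc(CCC(C=O)CCC(C)=O)cc(OC)c3)cc2)cc(OC)cc1OCc1ccccc1 | intermediate
18 | methyl 2-(benzyloxy)-6-{2-[4-(3-[2-(2-hydroxy-4-oxocyclohexyl)ethyl]-5-methoxyphenoxy)phenyl]ethyl}-4-methoxybenzoate (racemic mixture of diastereomers, not isolated) | COC(=O)c1c(CCc2ccc(Oc3cc(CCC4CCC(=O)CC4O)cc(OC)c3)cc2)cc(OC)cc1OCc1ccccc1 | intermediate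
19 | methyl 2-(benzyloxy)-4-methoxy-6-{2-[4-(3-methoxy-5-[2-(4-oxocyclohex-2-en-1-yl)ethyl]phenoxy)phenyl]ethyl}benzoate (racemic) | COC(=O)c1c(CCc2ccc(Oc3cc(CCC4C=CC(=O)CC4)cc(OC)c3)cc2)cc(OC)cc1OCc1ccccc1 | intermediate
20 | methyl 2-(benzyloxy)-4-methoxy-6-{2-[4-(3-methoxy-5-[2-(4-oxocyclohexa-2,5-dien-1-yl)ethyl]phenoxy)phenyl]ethyl}benzoate (not isolated) | COC(=O)c1c(CCc2ccc(Oc3cc(CCC4C=CC(=O)C=C4)cc(OC)c3)cc2)cc(OC)cc1OCc1ccccc1 | intermediate
21 | methyl 2-(benzyloxy)-6-{2-[4-(3-[2-(4-hydroxyphenyl)ethyl]-5-methoxyphenoxy)phenyl]ethyl}-4-methoxybenzoate | COC(=O)c1c(CCc2ccc(Oc3cc(CCc4ccc(O)cc4)cc(OC)c3)cc2)cc(OC)cc1OCc1ccccc1 | intermediate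
22 | 2-(benzyloxy)-6-{2-[4-(3-[2-(4-hydroxyphenyl)ethyl]-5-methoxyphenoxy)phenyl]ethyl}-4-methoxybenzoic acid | OC(=O)c1c(CCc2ccc(Oc3cc(CCc4ccc(O)cc4)cc(OC)c3)cc2)cc(OC)cc1OCc1ccccc1 | intermediate
23 | 2-hydroxy-6-{2-[4-(3-[2-(4-hydroxyphenyl)ethyl]-5-methoxyphenoxy)phenyl]ethyl}-4-methoxybenzoic acid (CNP0188714.0) | COc1cc(CCc2ccc(O)cc2)cc(Oc2ccc(CCc3cc(OC)cc(O)c3C(=O)O)cc2)c1 | target

**Count and risks**

Total step count: 12. Longest linear sequence: 10 steps (steps 1, 2, 3, 6, 7, 8, 9, 10, 11, 12 from compound 1; the branch from compound 6 is 9 steps).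

Steps most likely to fail:

1. Step 9. Amine-catalysed self-condensation of the aldehyde, polymerisation of 15, a second conjugate addition at the α-carbon, or incomplete closure and dehydration could all erode the yield on a late intermediate. The fallback gives up building ring A and buys it as an arene; it sets out from bromide 10 and comes back to the route at phenol 21. 4-tert-Butoxystyrene would be hydroborated with 9-BBN in THF to 9-[2-(4-tert-butoxyphenyl)ethyl]-9-borabicyclo[3.3.1]nonane F1. This borane would be coupled with 10 under the conditions of step 7 (PdCl2(dppf), aqueous K3PO4, DMF, 60 °C) to give methyl 2-(benzyloxy)-6-{2-[4-(3-{2-[4-(tert-butoxy)phenyl]ethyl}-5-methoxyphenoxy)phenyl]ethyl}-4-methoxybenzoate F2. CF3CO2H in CH2Cl2 at 0 °C should then cleave the aryl tert-butyl ether, which the benzyl ether and the ester survive, to give 21.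

2. Step 10. The catalyst may aggregate to palladium metal before conversion is complete, or oxidation may begin at the benzylic CH2–CH2 bridges. The fallback sets out from enone 19 and comes back at dienone 20, which tautomerises to 21. Soft enolisation with TMSOTf and Et3N in CH2Cl2 at 0 °C should give the cross-conjugated silyl dienol ether, methyl 2-(benzyloxy)-4-methoxy-6-{2-[4-(3-methoxy-5-{2-[4-(trimethylsilyloxy)cyclohexa-2,4-dien-1-yl]ethyl}phenoxy)phenyl]ethyl}benzoate F3. A Saegusa–Ito oxidation with one equivalent of Pd(OAc)2 in MeCN at room temperature, needing neither oxygen nor heat, would then deliver 20 and hence 21.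

3. Step 6. Claisen-type self-condensation of the toluate anion with the ester of unreacted 8, or a second alkylation at the newly formed benzylic CH2, may outrun the SN2 step. The fallback sets out from 8 (as its anion 9) and aldehyde 3 and comes back at 10. Anion 9 would be added at −78 °C to the much faster electrophile 3, and the resulting alkoxide should close onto the ester to give racemic 8-(benzyloxy)-3-[4-(3-bromo-5-methoxyphenoxy)phenyl]-6-methoxy-3,4-dihydroisocoumarin F4. KOC(CH3)3 in DMSO would open the lactone by E1cB elimination to (E)-2-(benzyloxy)-6-{2-[4-(3-bromo-5-methoxyphenoxy)phenyl]ethenyl}-4-methoxybenzoic acid F5. MeI and K2CO3 in DMF would give its methyl ester, methyl (E)-2-(benzyloxy)-6-{2-[4-(3-bromo-5-methoxyphenoxy)phenyl]ethenyl}-4-methoxybenzoate F6. Diimide (TsNHNH2, NaOAc, aqueous DME, reflux) should then saturate the stilbene double bond without touching the aryl bromide or the benzyl ether, giving 10.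

Further compounds
F1 | step 9 | 9-[2-(4-tert-butoxyphenyl)ethyl]-9-borabicyclo[3.3.1]nonane | CC(C)(C)Oc1ccc(CCB2C3CCCC2CCC3)cc1
F2 | step 9 | methyl 2-(benzyloxy)-6-{2-[4-(3-{2-[4-(tert-butoxy)phenyl]ethyl}-5-methoxyphenoxy)phenyl]ethyl}-4-methoxybenzoate | COC(=O)c1c(CCc2ccc(Oc3cc(CCc4ccc(OC(C)(C)C)cc4)cc(OC)c3)cc2)cc(OC)cc1OCc1ccccc1
F3 | step 10 | methyl 2-(benzyloxy)-4-methoxy-6-{2-[4-(3-methoxy-5-{2-[4-(trimethylsilyloxy)cyclohexa-2,4-dien-1-yl]ethyl}phenoxy)phenyl]ethyl}benzoate (racemic) | COC(=O)c1c(CCc2ccc(Oc3cc(CCC4CC=C(O[Si](C)(C)C)C=C4)cc(OC)c3)cc2)cc(OC)cc1OCc1ccccc1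
F4 | step 6 | 8-(benzyloxy)-3-[4-(3-bromo-5-methoxyphenoxy)phenyl]-6-methoxy-3,4-dihydroisocoumarin (racemic) | COc1cc(Br)cc(Oc2ccc(C3Cc4cc(OC)cc(OCc5ccccc5)c4C(=O)O3)cc2)c1
F5 | step 6 | (E)-2-(benzyloxy)-6-{2-[4-(3-bromo-5-methoxyphenoxy)phenyl]ethenyl}-4-methoxybenzoic acid | OC(=O)c1c(/C=C/c2ccc(Oc3cc(Br)cc(OC)c3)cc2)cc(OC)cc1OCc1ccccc1
F6 | step 6 | methyl (E)-2-(benzyloxy)-6-{2-[4-(3-bromo-5-methoxyphenoxy)phenyl]ethenyl}-4-methoxybenzoate | COC(=O)c1c(/C=C/c2ccc(Oc3cc(Br)cc(OC)c3)cc2)cc(OC)cc1OCc1ccccc1
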